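The route rests on cutting the cyclobutane bond C6–C11, which links the bridgehead CH beside the enone carbonyl (C6) to the methyl-bearing quaternary carbon beside the tiglate carbinol (C11). Because C7=O and the oxygen on C1 flank this bond in a 1,4-relationship, both ends are ketone α′-carbons of a cis-fused cyclohexenone–cycloheptenone. Oxidative coupling of its bis-enolate across the ring fusion closes the four-membered ring and in the same operation turns the fused 6–7 bicycle into the bicyclo[3.1.1]heptenone and the bicyclo[4.1.1]octenone. The precursor is assembled by an aminocatalytic cyclohexenone synthesis, an Ireland–Claisen chirality relay, ring-closing metathesis and allylic oxidation; conjugate borylation, Evans–Tishchenko reduction and tigloylation complete the target.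

Key step: step 10

Numbering used for 16–26 (that of the target carbocycle): C1 tiglate carbinol, C2 CH2, C3 senecioate carbinol, C4 CMe2, C5 CH, C6 CH α to the ketone, C7 C=O, C8 =CH, C9 =C(CH3), C10 CH, C11 C(CH3); ring bonds C5–C6, C5–C10, C10–C11, C11–C1 and (from 19 on) C6–C11.
Assumption: the C-methyl centre made in step 5 (later C11) is erased in step 10, so 10–13 and 15–17 are drawn as one epimer and a mixture is carried forward.
Assumption: the ligand antipode named in step 11 is taken to deliver boron to the C3 face shown; the sense would be confirmed on the first run and the mirror-image ligand used if it is opposite.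

Step 1
Reactants: 1 methyl 3,3-dimethylpent-4-enoate
Product: 2 3,3-dimethylpent-4-enal
Conditions: iBu2AlH (1.05 equiv), CH2Cl2, −78 °C; MeOH, then aq. potassium sodium tartrate
Reagents that add atoms: none
Why: DIBAL-H partial reduction: at −78 °C the aluminium hemiacetal formed by one hydride transfer is stable and collapses to the aldehyde only on work-up, and the isolated vinyl group does not react.

Step 2
Reactants: 2 3,3-dimethylpent-4-enal; 3 pent-1-en-3-one
Product: 5 (4R)-2-methyl-4-(2-methylbut-3-en-2-yl)cyclohex-2-en-1-one, via keto aldehyde 4 (not isolated)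
Conditions: (S)-α,α-diphenylprolinol trimethylsilyl ether (10 mol %), ethyl 3,4-dihydroxybenzoate (20 mol %), neat, 4 °C; then LiOH (0.2 equiv), iPrOH, rt
Reagents that add atoms: none
Why: Enamine-catalysed Michael addition (diarylprolinol silyl ether catalysis) followed by intramolecular aldol condensation: the bulky silyloxydiphenylmethyl group shields one face of the E-enamine so that the (S)-catalyst should give the (2S)-aldehyde 4, and the ethyl ketone enolate then condenses with the aldehyde to the 2-methylcyclohexenone, in which the same centre is C4 with R descriptor.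

Step 3
Reactants: 5 (4R)-2-methyl-4-(2-methylbut-3-en-2-yl)cyclohex-2-en-1-one
Product: 6 (1S,4R)-2-methyl-4-(2-methylbut-3-en-2-yl)cyclohex-2-en-1-ol (cis)
Conditions: (R)-2-methyl-CBS-oxazaborolidine (20 mol %), catecholborane (1.5 equiv), toluene, −78 °C; aq. NaOH work-up
Reagents that add atoms: none
Why: Corey–Bakshi–Shibata reduction under reagent control: with the α-methylated alkene arm as the large ketone substituent the (R)-oxazaborolidine should deliver hydride to the face that gives the 1S carbinol (hydroxyl cis to the C4 side chain) regardless of the remote C4 centre, and catecholborane reduces only the activated ketone, not the vinyl group.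

Step 4
Reactants: 6 (1S,4R)-2-methyl-4-(2-methylbut-3-en-2-yl)cyclohex-2-en-1-ol; 7 propanoyl chloride
Product: 8 (1S,4R)-2-methyl-4-(2-methylbut-3-en-2-yl)cyclohex-2-en-1-yl propanoate (cis)
Conditions: pyridine, DMAP (5 mol %), CH2Cl2, 0 °C
Reagents that add atoms: none
Why: Acylation of the secondary allylic alcohol by the acid chloride under nucleophilic (DMAP) catalysis leaves both stereocentres untouched.

Step 5
Reactants: 8 (1S,4R)-2-methyl-4-(2-methylbut-3-en-2-yl)cyclohex-2-en-1-yl propanoate
Product: 11 (2R)-2-[(1S,6R)-2-methyl-6-(2-methylbut-3-en-2-yl)cyclohex-2-en-1-yl]propanoic acid, via silyl ketene acetal 9 (not isolated), via trimethylsilyl ester 10 (not isolated)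
Conditions: LiN(iPr)2 (LDA, 1.3 equiv), Me3SiCl (1.5 equiv, present from the start), THF, −78 °C → 65 °C; then 1 M HCl
Reagents that add atoms: chlorotrimethylsilane, C[Si](C)(C)Cl (silicon in intermediates 9 and 10 only)
Why: Ireland–Claisen rearrangement: the silyl ketene acetal 9 undergoes a suprafacial [3,3] shift across the ring O–C1–C2=C3 unit, so the new C–C bond forms at C3 on the face that carried the ester oxygen and hence cis to the neighbouring 2-methylbut-3-en-2-yl group (which sits pseudoequatorial and leaves the C–O bond pseudoaxial as the shift requires), while the α-methyl centre is of no consequence.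

Step 6
Reactants: 11 (2R)-2-[(1S,6R)-2-methyl-6-(2-methylbut-3-en-2-yl)cyclohex-2-en-1-yl]propanoic acid
Product: 13 (2R)-N-methoxy-N-methyl-2-[(1S,6R)-2-methyl-6-(2-methylbut-3-en-2-yl)cyclohex-2-en-1-yl]propanamide, via acyl imidazolide 12 (not isolated)
Conditions: 1,1′-carbonyldiimidazole (1.3 equiv), CH2Cl2, rt; then MeNH(OMe)·HCl (1.5 equiv), rt
Reagents that add atoms: 1,1′-carbonyldiimidazole, O=C(n1ccnc1)n1ccnc1 (imidazolyl in intermediate 12 only); N,O-dimethylhydroxylamine hydrochloride, CNOC.Cl
Why: Weinreb amide formation through the acyl imidazolide, an activation that tolerates the α-branched acid and leaves both alkenes and the ring stereocentres untouched.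

Step 7
Reactants: 13 (2R)-N-methoxy-N-methyl-2-[(1S,6R)-2-methyl-6-(2-methylbut-3-en-2-yl)cyclohex-2-en-1-yl]propanamide; 14 vinylmagnesium bromide
Product: 15 (4R)-4-[(1S,6R)-2-methyl-6-(2-methylbut-3-en-2-yl)cyclohex-2-en-1-yl]pent-1-en-3-one
Conditions: THF, 0 °C; inverse quench into cold 1 M HCl
Reagents that add atoms: none
Why: Weinreb ketone synthesis: the chelated tetrahedral magnesium adduct resists a second addition and the inverse acidic quench protonates the released amine before it can add to the new vinyl ketone.

Step 8
Reactants: 15 (4R)-4-[(1S,6R)-2-methyl-6-(2-methylbut-3-en-2-yl)cyclohex-2-en-1-yl]pent-1-en-3-one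
Product: 16 (4aS,5R,9aR)-4,5,9,9-tetramethyl-1,2,4a,5,9,9a-hexahydro-6H-benzo[7]annulen-6-one (cis-fused bicyclo[5.4.0]undecadienone; C1=O; C2=C3; C8=C9)
Conditions: second-generation Hoveyda–Grubbs catalyst [RuCl2(H2IMes)(=CH-C6H4-2-OiPr)] (10 mol %), toluene (0.005 M), 80 °C, argon sparge
Reagents that add atoms: none
Why: Ring-closing metathesis: the cis disposition of the two side arms on the cyclohexene holds the enone vinyl group and the 1,1-dimethylallyl alkene together so that a phosphine-free ruthenium carbene can close the cycloheptenone with loss of ethene, the trisubstituted ring alkene being too hindered to take part.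

Step 9
Reactants: 16 cis-fused bicyclic dienone
Product: 17 (4aS,5R,9aR)-4,5,9,9-tetramethyl-4a,5,9,9a-tetrahydro-1H-benzo[7]annulene-2,6-dione (cis-fused bis-enone; C1=O; C7=O)
Conditions: CrO3 (15 equiv), 3,5-dimethylpyrazole (15 equiv), CH2Cl2, −20 °C
Reagents that add atoms: chromium trioxide, O=[Cr](=O)=O
Why: Allylic oxidation with the CrO3–3,5-dimethylpyrazole complex: as in the oxidation of α-pinene to verbenone, a trisubstituted cyclohexene is attacked at the ring methylene on its CH terminus (C7) to give the β,β-disubstituted enone, the ring-fusion C10–H being shielded and the cycloheptenone having no allylic hydrogen.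

Step 10
Reactants: 17 cis-fused bis-enone
Product: 19 tricyclic bis-enone (5S,6R,10R,11R; C1=O; C2=C3; C7=O; C8=C9; cyclobutane C5–C6–C11–C10), via dilithium bis-dienolate 18 (not isolated)
Conditions: 17 added to LiN(iPr)2 (2.3 equiv), THF, −78 °C, 1 h; then [Fe(DMF)3Cl2][FeCl4] (1.2 equiv, trivalent iron) in DMF, −78 °C → rt
Reagents that add atoms: lithium diisopropylamide, [Li+].CC(C)[N-]C(C)C (lithium in intermediate 18 only)
Why: Proposed new method: inverse addition of 17 to excess LiN(iPr)2 removes the two α′-protons kinetically (C6–H of the cyclohexenone; C11–H of the cycloheptenone, which has no γ-hydrogen because C4 is quaternary) to give bis-dienolate 18, and trivalent iron then takes one electron from an enolate so that the resulting α-keto radical adds to the neighbouring enolate carbon, a second electron transfer turning the ketyl into the 1,4-diketone. The closest known reaction type is the intramolecular oxidative coupling of ketone, ester or amide bis-enolates with trivalent iron, divalent copper or iodine, which gives cyclic 1,4-dicarbonyls including small and bridged rings, but no transannular ketone–ketone case that closes a cyclobutane is known. The new C6–C11 bond closes the cyclobutane C5–C6–C11–C10 in a 4-exo mode across the C5–C10 fusion bond, and the same bond completes the bicyclo[3.1.1]heptenone (C11 bridging C6 and C10 of the six-membered ring) and the bicyclo[4.1.1]octenone (C6 bridging C5 and C11 of the seven-membered ring). C6 and C11 are dictated by C5 and C10, because a one-atom bridge can only form on the face of the cis-fused bicycle that carries C4 and C11, so both C11 epimers of 17 converge on 19. The step needs α′,α′ C–C coupling rather than γ-coupling, C–O coupling, transannular aldol addition or dehydrogenation, and this is secured by complete bis-enolisation at −78 °C before the oxidant is added (no free carbonyl, no extended enolate), by the carbon-centred spin density of α-keto radicals and by the cis fusion, which holds C6 and C11 gauche and within bonding reach. Bond formation from two enolates is strongly exergonic, which should pay for the ring strain, and the new centres (a bridgehead CH and a quaternary carbon) can neither enolise nor be oxidised further.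

Step 11
Reactants: 19 tricyclic bis-enone
Product: 21 tricyclic β-hydroxy ketone (3R,5S,6R,10R,11R; C1=O; C3–OH; C7=O; C8=C9), via pinacol boronate 20 (not isolated)
Conditions: CuCl (10 mol %), (R)-1-[(S)-2-(diphenylphosphino)ferrocenyl]ethyldicyclohexylphosphine (11 mol %), NaOtBu (15 mol %), B2pin2 (1.2 equiv), MeOH (2 equiv), THF, 0 °C → rt; then NaBO3·4H2O, THF–H2O, rt
Reagents that add atoms: bis(pinacolato)diboron, CC1(C)OB(OC1(C)C)B1OC(C)(C)C(C)(C)O1 (boron in intermediate 20 only); sodium perborate, [Na+].[O-]OB=O (hydroxyl oxygen of 21)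
Why: Copper–boryl conjugate addition (β-borylation) should occur at the disubstituted cycloheptenone alkene and not at the β,β-disubstituted enone of the bicyclo[3.1.1]heptenone, the chiral bisphosphine chooses the face of C3 because the two faces differ only through the remote C7=O/C9–CH3 pair, and perborate oxidation replaces boron by hydroxyl with retention to set 3R.

Step 12
Reactants: 21 tricyclic β-hydroxy ketone; 22 3-methylbut-2-enal
Product: 23 anti-1,3-diol mono-senecioate (1R,3R,5S,6R,10R,11R; C1–OH free; C3–O-(3-methylbut-2-enoyl))
Conditions: SmI2 (0.3 equiv, divalent samarium) premixed with 22 (8 equiv), THF, −10 °C; then 21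
Reagents that add atoms: none
Why: Evans–Tishchenko reduction: the samarium-bound hemiacetal formed from the C3 hydroxyl and aldehyde 22 passes its hydride to C1 within a six-membered transition state on the face of the C3 oxygen, which should give the 1,3-anti (trans) product with C3 acylated as the 3-methylbut-2-enoate and the new 1R hydroxyl free, while premixing leaves no divalent samarium to reduce the enone.

Step 13
Reactants: 23 anti-1,3-diol mono-senecioate; 24 tiglic acid
Product: 26 CNP0277258.1 (1R,3R,5S,6R,10R,11R; C1 tiglate; C3 senecioate), via mixed anhydride 25 (not isolated)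
Conditions: 24, 2,4,6-trichlorobenzoyl chloride, Et3N, toluene, rt; then 23, DMAP, 40 °C
Reagents that add atoms: 2,4,6-trichlorobenzoyl chloride, O=C(Cl)c1c(Cl)cc(Cl)cc1Cl (aroyl group in intermediate 25 only)
Why: Yamaguchi esterification: DMAP transfers the tigloyl group of mixed anhydride 25 to the hindered C1 hydroxyl, the E geometry is that of the purchased acid, and the trans relation of the two oxygens on the rigid ring prevents acyl migration.

Compound list
1 | methyl 3,3-dimethylpent-4-enoate | COC(=O)CC(C)(C)C=C | starting material
2 | 3,3-dimethylpent-4-enal | O=CCC(C)(C)C=C | intermediate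
3 | pent-1-en-3-one (ethyl vinyl ketone) | CCC(=O)C=C | starting material
4 | (2S)-2-(2-methylbut-3-en-2-yl)-5-oxoheptanal (keto aldehyde, formed in the flask) | CCC(=O)CC[C@@H](C(C)(C)C=C)C=O | intermediate
5 | (4R)-2-methyl-4-(2-methylbut-3-en-2-yl)cyclohex-2-en-1-one | O=C1CC[C@@H](C(C)(C)C=C)C=C1C | intermediate
6 | (1S,4R)-2-methyl-4-(2-methylbut-3-en-2-yl)cyclohex-2-en-1-ol (cis) | O[C@H]1CC[C@@H](C(C)(C)C=C)C=C1C | intermediate
7 | propanoyl chloride | CCC(=O)Cl | starting material
8 | (1S,4R)-2-methyl-4-(2-methylbut-3-en-2-yl)cyclohex-2-en-1-yl propanoate (cis) | CCC(=O)O[C@H]1CC[C@@H](C(C)(C)C=C)C=C1C | intermediate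
9 | (E)-1-{[(1S,4R)-2-methyl-4-(2-methylbut-3-en-2-yl)cyclohex-2-en-1-yl]oxy}-1-(trimethylsilyloxy)prop-1-ene (silyl ketene acetal, formed in the flask) | C/C=C(/O[Si](C)(C)C)O[C@H]1CC[C@@H](C(C)(C)C=C)C=C1C | intermediate
10 | trimethylsilyl (2R)-2-[(1S,6R)-2-methyl-6-(2-methylbut-3-en-2-yl)cyclohex-2-en-1-yl]propanoate (formed in the flask) | C[Si](C)(C)OC(=O)[C@H](C)[C@H]1C(C)=CCC[C@H]1C(C)(C)C=C | intermediate
11 | (2R)-2-[(1S,6R)-2-methyl-6-(2-methylbut-3-en-2-yl)cyclohex-2-en-1-yl]propanoic acid (ring substituents cis) | OC(=O)[C@H](C)[C@H]1C(C)=CCC[C@H]1C(C)(C)C=C | intermediate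
12 | (2R)-1-(1H-imidazol-1-yl)-2-[(1S,6R)-2-methyl-6-(2-methylbut-3-en-2-yl)cyclohex-2-en-1-yl]propan-1-one (acyl imidazolide, formed in the flask) | O=C(n1ccnc1)[C@H](C)[C@H]1C(C)=CCC[C@H]1C(C)(C)C=C | intermediate
13 | (2R)-N-methoxy-N-methyl-2-[(1S,6R)-2-methyl-6-(2-methylbut-3-en-2-yl)cyclohex-2-en-1-yl]propanamide | CON(C)C(=O)[C@H](C)[C@H]1C(C)=CCC[C@H]1C(C)(C)C=C | intermediate
14 | vinylmagnesium bromide | C=C[Mg]Br | starting material
15 | (4R)-4-[(1S,6R)-2-methyl-6-(2-methylbut-3-en-2-yl)cyclohex-2-en-1-yl]pent-1-en-3-one | C=CC(=O)[C@H](C)[C@H]1C(C)=CCC[C@H]1C(C)(C)C=C | intermediate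
16 | (4aS,5R,9aR)-4,5,9,9-tetramethyl-1,2,4a,5,9,9a-hexahydro-6H-benzo[7]annulen-6-one (cis-fused cycloheptenone–methylcyclohexene; 5R,10S,11R in carbocycle numbering) | O=C1C=CC(C)(C)[C@@H]2CCC=C(C)[C@@H]2[C@H]1C | intermediate
17 | (4aS,5R,9aR)-4,5,9,9-tetramethyl-4a,5,9,9a-tetrahydro-1H-benzo[7]annulene-2,6-dione (cis-fused cyclohexenone–cycloheptenone; 5R,10S,11R in carbocycle numbering) | O=C1C=CC(C)(C)[C@@H]2CC(=O)C=C(C)[C@@H]2[C@H]1C | intermediate
18 | dilithium bis-dienolate of 17 (C6=C7–OLi and C11=C1–OLi; C5 and C10 as in 17; formed in the flask) | [Li+].[Li+].[O-]C1=C(C)[C@H]2C(C)=CC([O-])=C[C@H]2C(C)(C)C=C1 | intermediate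
19 | tricyclic bis-enone: (5S,6R,10R,11R)-4,4,9,11-tetramethyl carbocycle with C1=O, C2=C3, C7=O, C8=C9 and cyclobutane C5–C6–C11–C10 | O=C1C=CC(C)(C)[C@@H]2[C@H]3C(=O)C=C(C)[C@@H]2[C@]31C | intermediate
20 | 3-(4,4,5,5-tetramethyl-1,3,2-dioxaborolan-2-yl) ketone from 19 (boron on C3, same face as the hydroxyl of 21; formed in the flask) | O=C1C[C@@H](B2OC(C)(C)C(C)(C)O2)C(C)(C)[C@@H]2[C@H]3C(=O)C=C(C)[C@@H]2[C@]31C | intermediate
21 | tricyclic β-hydroxy ketone: (3R,5S,6R,10R,11R)-3-hydroxy-4,4,9,11-tetramethyl carbocycle with C1=O, C7=O, C8=C9 | O=C1C[C@@H](O)C(C)(C)[C@@H]2[C@H]3C(=O)C=C(C)[C@@H]2[C@]31C | intermediate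
22 | 3-methylbut-2-enal | CC(C)=CC=O | starting material
23 | anti-1,3-diol mono-senecioate: (1R,3R,5S,6R,10R,11R)-1-hydroxy-3-(3-methylbut-2-enoyloxy) tricycle with C7=O, C8=C9 | O[C@@H]1C[C@@H](OC(=O)C=C(C)C)C(C)(C)[C@@H]2[C@H]3C(=O)C=C(C)[C@@H]2[C@]31C | intermediate
24 | tiglic acid, (E)-2-methylbut-2-enoic acid | C/C=C(\C)C(=O)O | starting material
25 | (E)-2-methylbut-2-enoic 2,4,6-trichlorobenzoic anhydride (formed in the flask) | C/C=C(\C)C(=O)OC(=O)c1c(Cl)cc(Cl)cc1Cl | intermediate
26 | CNP0277258.1: (1R,3R,5S,6R,10R,11R)-1-[(E)-2-methylbut-2-enoyloxy]-3-(3-methylbut-2-enoyloxy) tricycle with C7=O, C8=C9 | C/C=C(\C)C(=O)O[C@@H]1C[C@@H](OC(=O)C=C(C)C)C(C)(C)[C@@H]2[C@H]3C(=O)C=C(C)[C@@H]2[C@]31C | target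

Total step count: 13. Longest linear sequence: 13 steps (from 1; all other inputs are purchased).

Steps most likely to fail

Step 10 (proposed new method). The oxidation may take other courses than the strained C–C closure: C–O bond formation between one enolate carbon and the other enolate oxygen, transannular aldol addition if bis-enolisation is incomplete, intermolecular dimerisation, or further dehydrogenation. The fallback uses known two-electron chemistry, sets out from 17 and returns at 19. One equivalent of LiN(iPr)2 at −78 °C removes the more accessible C6 methylene proton and Me3SiCl traps the enolate as the 7-(trimethylsilyloxy) dienol ether F1. N-Bromosuccinimide in THF at −78 °C brominates C6 on the face away from the neighbouring C4 quaternary carbon and gives the 6-bromo bis-enone F2. KOtBu in tBuOH–THF at 0 °C then forms the C11 enolate reversibly, and this displaces the bromide from the rear in a 4-exo-tet enolate alkylation of the kind that closes bicyclo[3.1.1]heptanones, to give 19. Enolisation of F2 at C6 is reversible and unproductive.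

Step 11. Boryl transfer to C3 may be slow because C3 is flanked by the quaternary C4, and the ligand may fail to impose one face. The fallback sets out from 19 and returns at 21. Weitz–Scheffer epoxidation (30% H2O2, NaOH, MeOH, 0 °C) uses a small anionic nucleophile that should reach the disubstituted cycloheptenone alkene in preference to the hindered trisubstituted enone; it gives the 2,3-epoxy ketone F3, with the face now chosen by the substrate alone. Reductive cleavage of the Cα–O bond with the selenoborate made from PhSeSePh and NaBH4 in EtOH–AcOH, a reagent that leaves enones and the cyclobutane intact, then gives 21.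

Step 8. Both alkenes are poor metathesis partners, one electron-poor and the other on a quaternary carbon, so initiation and ring closure may be slow and catalyst decay or oligomerisation may take over. The fallback sets out from 15 and returns at 16. Luche reduction (NaBH4, CeCl3·7H2O, MeOH, −40 °C) gives the dienol F4 as a mixture at the carbinol centre. Its allylic alcohol loads a ruthenium carbene readily, so ring-closing metathesis with the second-generation Grubbs catalyst [RuCl2(H2IMes)(PCy3)(=CHPh)] in CH2Cl2 at 40 °C should close the bicyclic cycloheptenol F5. Dess–Martin periodinane then oxidises the allylic alcohol to 16.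

Further compounds
F1 | step 10 | 7-(trimethylsilyloxy) dienol ether of 17 (C6=C7–O–SiMe3; cycloheptenone unchanged) | O=C1C=CC(C)(C)[C@@H]2C=C(O[Si](C)(C)C)C=C(C)[C@@H]2[C@H]1C
F2 | step 10 | 6-bromo bis-enone (bromine on C6 trans to C4 and cis to H-5) | O=C1C=CC(C)(C)[C@@H]2[C@@H](Br)C(=O)C=C(C)[C@@H]2[C@H]1C
F3 | step 11 | 2,3-epoxy ketone of 19 (oxirane oxygen on the face of the C3–O bond of 21) | O=C1[C@H]2O[C@H]2C(C)(C)[C@@H]3[C@H]4C(=O)C=C(C)[C@@H]3[C@]41C
F4 | step 8 | 4-[(1S,6R)-2-methyl-6-(2-methylbut-3-en-2-yl)cyclohex-2-en-1-yl]pent-1-en-3-ol (carbinol centre as a mixture) | C=CC(O)[C@H](C)[C@H]1C(C)=CCC[C@H]1C(C)(C)C=C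
F5 | step 8 | cis-fused bicyclic cycloheptenol (C1 carbinol of 16, mixture at C1) | OC1C=CC(C)(C)[C@@H]2CCC=C(C)[C@@H]2[C@H]1C
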